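**Plan**

- Locants: chroman atoms plain (O1, C2 to C8a); norbornane atoms primed, with C2' the spiro carbon (= C2), C3' the CMe2 carbon, C1' and C4' the bridgeheads, C7' the one-carbon bridge.
- Retrosynthesis: cut the two aryl–CHO bonds (C6, C8) and the benzyl ethers, then C3'–C4' of the norbornane, then C2–C1' (cyclopentenyl onto an oxocarbenium ion) and C2–C3' (isopropenyl onto a lactone carbonyl), and last the pyranone ring of a 4-isobutylcoumarin (Pechmann).
- Enabling feature: the norbornane is a cyclopentane ring (C1', C7', C4', C5', C6') spanned by the two-carbon bridge C2'–C3', and C3' is a gem-dimethyl carbon beside the spiro centre. A tertiary C3' radical made from an isopropenyl group can therefore close onto a symmetric cyclopent-3-enyl ring held on C2.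
- Forward order: pyranone ring (step 1), saturated chroman with quaternary C2 (steps 3 to 6), bicyclo[2.2.1]heptane by radical closure (step 7), then debenzylation and twofold formylation.
- Stereochemistry: C4 (S) from a ligand-controlled copper hydride conjugate reduction; C2 (R) from attack on the oxocarbenium ion anti to the C4 isobutyl group; C1' (R) and C4' (S) from the choice between the two olefinic carbons in the radical closure, which must leave O1 endo.

Key step: step 7

Assumption: (R)-DTBM-SEGPHOS is taken to deliver hydride to the face of C4 that gives the 4S lactone; if the sense of induction is the reverse, the (S)-ligand is used.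

**Step 1**
Reactants: 1 phloroglucinol; 2 ethyl 5-methyl-3-oxohexanoate
Product: 3 5,7-dihydroxy-4-(2-methylpropyl)-2H-chromen-2-one
Conditions: conc. H2SO4, 0 °C → rt
Reagents that add atoms: none
Why: Pechmann condensation of the symmetric triol with the β-keto ester under strong acid can give only one constitution, the 4-isobutyl-5,7-dihydroxycoumarin, as in the known 4-propyl case.

**Step 2**
Reactants: 3 5,7-dihydroxy-4-(2-methylpropyl)-2H-chromen-2-one
Product: 4 5,7-bis(benzyloxy)-4-(2-methylpropyl)-2H-chromen-2-one
Conditions: BnBr, K2CO3, DMF, 50 °C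
Reagents that add atoms: benzyl bromide, BrCc1ccccc1
Why: Williamson etherification of both phenols gives benzyl ethers that should survive the organometallic, Lewis-acid and radical steps and can be removed by hydrogenolysis once no alkene is left.

**Step 3**
Reactants: 4 5,7-bis(benzyloxy)-4-(2-methylpropyl)-2H-chromen-2-one
Product: 5 (4S)-5,7-bis(benzyloxy)-4-(2-methylpropyl)-3,4-dihydro-2H-chromen-2-one
Conditions: Cu(OAc)2·H2O (cat.), (R)-DTBM-SEGPHOS (cat.), (EtO)2MeSiH, t-BuOH, toluene, 0 °C → rt
Reagents that add atoms: none
Why: Copper hydride asymmetric conjugate reduction of the β,β-disubstituted unsaturated lactone delivers hydride to C4 from the face chosen by the bisphosphine, which sets C4 as S, and tert-butanol protonates the copper enolate so that the lactone carbonyl is not reduced further.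

**Step 4**
Reactants: 5 (4S)-5,7-bis(benzyloxy)-4-(2-methylpropyl)-3,4-dihydro-2H-chromen-2-one; 6 2-bromopropene
Product: 8 (4S)-5,7-bis(benzyloxy)-4-(2-methylpropyl)-2-(prop-1-en-2-yl)-3,4-dihydro-2H-chromen-2-ol as its C2 anomers, via prop-1-en-2-yllithium 7 (not isolated)
Conditions: 6, t-BuLi (2 equiv), Et2O, −78 °C; then 5, THF, −78 °C; AcOH, −78 °C
Reagents that add atoms: none
Why: Bromine–lithium exchange followed by single addition of the alkenyllithium to the aryl lactone at −78 °C, where the tetrahedral lithium hemiketal alkoxide should persist until the acidic quench (lactone-to-lactol addition as used for 2-substituted chroman-2-ols), gives the lactol in equilibrium with its open hydroxy enone, and its C2 configuration does not matter because C2 is flattened again in step 6.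

**Step 5**
Reactants: 9 cyclopent-3-en-1-ol
Product: 10 4-iodocyclopent-1-ene
Conditions: I2, PPh3, imidazole, CH2Cl2, 0 °C → rt
Reagents that add atoms: iodine, II
Why: Appel-type iodination, in which iodide displaces the alkoxyphosphonium group of the secondary alcohol, involves no stereocentre because the carbinol carbon lies on the mirror plane of the ring.

**Step 6**
Reactants: 8 (4S)-5,7-bis(benzyloxy)-4-(2-methylpropyl)-2-(prop-1-en-2-yl)-3,4-dihydro-2H-chromen-2-ol; 10 4-iodocyclopent-1-ene
Product: 12 (2R,4S)-5,7-bis(benzyloxy)-2-(cyclopent-3-en-1-yl)-4-(2-methylpropyl)-2-(prop-1-en-2-yl)-3,4-dihydro-2H-chromene, via cyclopent-3-en-1-ylzinc iodide 11 (not isolated)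
Conditions: 10, Zn dust, LiCl, THF, 25 °C; then 8, BF3·OEt2, CH2Cl2, −78 → −20 °C
Reagents that add atoms: none
Why: Lewis-acid-promoted C-alkylation of a lactol through its oxocarbenium ion with an organozinc reagent, in which BF3 ionises C2 (where most of the positive charge sits) and the zinc reagent enters anti to the C4 isobutyl group as hydride and allylsilane do with 4-substituted chroman-2-ol hemiketals, places the cyclopentenyl group trans to isobutyl and makes C2 R.

**Step 7**
Reactants: 12 (2R,4S)-5,7-bis(benzyloxy)-2-(cyclopent-3-en-1-yl)-4-(2-methylpropyl)-2-(prop-1-en-2-yl)-3,4-dihydro-2H-chromene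
Product: 13 (1'R,2R,4S,4'S)-5,7-bis(benzyloxy)-3',3'-dimethyl-4-(2-methylpropyl)-3,4-dihydrospiro[chromene-2,2'-bicyclo[2.2.1]heptane], O1 endo on the norbornane
Conditions: Fe(acac)3 (0.3 equiv), PhSiH3 (3 equiv), tert-dodecanethiol (0.2 equiv, slow addition), EtOH/THF, 40 °C, 0.01 M, degassed
Reagents that add atoms: none
Why: Proposed new method: the iron hydride formed from Fe(acac)3 and PhSiH3 should transfer a hydrogen atom to the CH2 terminus of the 1,1-disubstituted isopropenyl group faster than to the 1,2-disubstituted ring alkene, giving the tertiary C3' radical, which adds to one olefinic carbon of the cyclopent-3-enyl ring to form C3'–C4', after which the secondary C5' radical takes hydrogen from the thiol and the thiyl radical is returned to the thiol by the silane or by divalent iron and ethanol. The closest known reactions are the cyclisation of the 2-(cyclopent-3-enyl)ethyl radical to the 2-norbornyl radical and Fe(acac)3/PhSiH3 hydrogen-atom-transfer reductive cyclisations of dienes, neither of which has been shown with a cyclopentenyl acceptor carried on a fully substituted ether carbon. The one ring closed is the five-membered ring C3'–C2'–C1'–C7'–C4', by 5-exo-trig attack, and because both olefinic carbons stand in the same 5-exo relation to the radical no other ring size can arise. C1' and C4' become stereogenic in this single event and their configuration (1'R,4'S) is decided by which of the two diastereotopic olefinic carbons is attacked, the bicycle tying the two centres to each other, while C2 and C4 are not touched. The step needs the closure that leaves O1 endo (over C6') and C3 exo, and the substrate offers for this only the smaller size of the ether oxygen compared with the C3 methylene in the crowded endo site, read from the C2 configuration set in step 6; the gem-dimethyl group and the quaternary C2 should favour ring closure over early reduction and over ring reopening.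

**Step 8**
Reactants: 13 (1'R,2R,4S,4'S)-5,7-bis(benzyloxy)-3',3'-dimethyl-4-(2-methylpropyl)-3,4-dihydrospiro[chromene-2,2'-bicyclo[2.2.1]heptane]
Product: 14 (1'R,2R,4S,4'S)-3',3'-dimethyl-4-(2-methylpropyl)-3,4-dihydrospiro[chromene-2,2'-bicyclo[2.2.1]heptane]-5,7-diol
Conditions: H2 (1 atm), Pd/C, EtOAc/MeOH, rt
Reagents that add atoms: none
Why: Hydrogenolysis of the two benzyl aryl ethers over palladium on carbon should cleave only the protecting groups, since no alkene is left and the aryl–O–C2 ether is not benzylic at carbon, so no stereocentre is touched.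

**Step 9**
Reactants: 14 (1'R,2R,4S,4'S)-3',3'-dimethyl-4-(2-methylpropyl)-3,4-dihydrospiro[chromene-2,2'-bicyclo[2.2.1]heptane]-5,7-diol
Product: 16 (1'R,2R,4S,4'S)-5,7-dihydroxy-3',3'-dimethyl-4-(2-methylpropyl)-3,4-dihydrospiro[chromene-2,2'-bicyclo[2.2.1]heptane]-6,8-dicarbaldehyde, via the 6,8-bis(dimethyliminiomethyl) dichloride 15 (not isolated)
Conditions: POCl3, DMF, MeCN, 0 → 40 °C; then H2O, 60 °C
Reagents that add atoms: N,N-dimethylformamide, CN(C)C=O; water, O
Why: Vilsmeier–Haack formylation, in which the chloroiminium ion attacks the two free ring positions C6 and C8 (each ortho or para to three oxygen donors) and water hydrolyses the bis(iminium) salt, should give the dialdehyde as in the twofold formylation of phloroglucinol itself.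

**Compound list**

1 | phloroglucinol (benzene-1,3,5-triol) | Oc1cc(O)cc(O)c1 | starting material
2 | ethyl 5-methyl-3-oxohexanoate | CCOC(=O)CC(=O)CC(C)C | starting material
3 | 5,7-dihydroxy-4-(2-methylpropyl)-2H-chromen-2-one | CC(C)CC1=CC(=O)Oc2cc(O)cc(O)c12 | intermediate
4 | 5,7-bis(benzyloxy)-4-(2-methylpropyl)-2H-chromen-2-one | CC(C)CC1=CC(=O)Oc2cc(OCc3ccccc3)cc(OCc3ccccc3)c12 | intermediate
5 | (4S)-5,7-bis(benzyloxy)-4-(2-methylpropyl)-3,4-dihydro-2H-chromen-2-one | CC(C)C[C@H]1CC(=O)Oc2cc(OCc3ccccc3)cc(OCc3ccccc3)c21 | intermediate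
6 | 2-bromopropene | CC(Br)=C | starting material
7 | prop-1-en-2-yllithium (formed in the flask) | [Li]C(C)=C | intermediate
8 | (4S)-5,7-bis(benzyloxy)-4-(2-methylpropyl)-2-(prop-1-en-2-yl)-3,4-dihydro-2H-chromen-2-ol (both C2 anomers; ring-chain tautomer of the hydroxy enone) | CC(C)C[C@H]1CC(O)(C(C)=C)Oc2cc(OCc3ccccc3)cc(OCc3ccccc3)c21 | intermediate
9 | cyclopent-3-en-1-ol | OC1CC=CC1 | starting material
10 | 4-iodocyclopent-1-ene | IC1CC=CC1 | intermediate
11 | cyclopent-3-en-1-ylzinc iodide (formed in the flask) | I[Zn]C1CC=CC1 | intermediate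
12 | (2R,4S)-5,7-bis(benzyloxy)-2-(cyclopent-3-en-1-yl)-4-(2-methylpropyl)-2-(prop-1-en-2-yl)-3,4-dihydro-2H-chromene (cyclopentenyl trans to isobutyl) | CC(C)C[C@H]1C[C@@](C(C)=C)(Oc3cc(OCc4ccccc4)cc(OCc4ccccc4)c31)C1CC=CC1 | intermediate
13 | (1'R,2R,4S,4'S)-5,7-bis(benzyloxy)-3',3'-dimethyl-4-(2-methylpropyl)-3,4-dihydrospiro[chromene-2,2'-bicyclo[2.2.1]heptane] (O1 endo, C3 exo) | CC(C)C[C@H]1C[C@@]2(Oc3cc(OCc4ccccc4)cc(OCc4ccccc4)c31)[C@@H]1CC[C@@H](C1)C2(C)C | intermediate
14 | (1'R,2R,4S,4'S)-3',3'-dimethyl-4-(2-methylpropyl)-3,4-dihydrospiro[chromene-2,2'-bicyclo[2.2.1]heptane]-5,7-diol | CC(C)C[C@H]1C[C@@]2(Oc3cc(O)cc(O)c31)[C@@H]1CC[C@@H](C1)C2(C)C | intermediate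
15 | 6,8-bis(dimethyliminiomethyl) derivative of 14, dichloride (formed in the flask) | CC(C)C[C@H]1C[C@@]2(Oc3c(C=[N+](C)C)c(O)c(C=[N+](C)C)c(O)c31)[C@@H]1CC[C@@H](C1)C2(C)C.[Cl-].[Cl-] | intermediate
16 | (1'R,2R,4S,4'S)-5,7-dihydroxy-3',3'-dimethyl-4-(2-methylpropyl)-3,4-dihydrospiro[chromene-2,2'-bicyclo[2.2.1]heptane]-6,8-dicarbaldehyde (CNP0150011.1) | CC(C)C[C@H]1C[C@@]2(Oc3c(C=O)c(O)c(C=O)c(O)c31)[C@@H]1CC[C@@H](C1)C2(C)C | target

**Step count and risks**

Total: 9 steps. Longest linear sequence: 8 steps (steps 1 to 4 and 6 to 9, from phloroglucinol).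

Steps most likely to fail:

1. Step 7 (radical bicyclisation). The tertiary radical may be reduced before it cyclises, may expel the aryloxy group by β-scission of C2–O1, may reopen after closure, or may close onto the other olefinic carbon so that C3 rather than O1 ends endo; thiyl addition to the ring alkene can also compete.

2. Step 6 (C2 quaternary centre). The zinc reagent may attack the terminal carbon of the isopropenyl group instead of C2, the oxocarbenium ion may lose a proton to a dienyl ether, the secondary alkylzinc may transfer a β-hydride, or the two faces of C2 may be poorly distinguished. Fallback, setting out from 8 and returning at 12: iodide 10 would be converted with Mg in THF into cyclopent-3-en-1-ylmagnesium iodide F1. With CeCl3 at −78 °C, F1 would add to the ketone carbonyl of the open hydroxy-enone form of 8 to give the phenolic tertiary allylic alcohol (5S)-5-[2,4-bis(benzyloxy)-6-hydroxyphenyl]-3-(cyclopent-3-en-1-yl)-2,7-dimethyloct-1-en-3-ol F2. Acid-catalysed cyclodehydration (camphorsulfonic acid, CH2Cl2, 0 °C) through the tertiary allylic cation would close the chroman ring to 12. Control at C2 would then rest on the ring closure, and 12 would be separated by chromatography from its C2 epimer, (2S,4S)-5,7-bis(benzyloxy)-2-(cyclopent-3-en-1-yl)-4-(2-methylpropyl)-2-(prop-1-en-2-yl)-3,4-dihydro-2H-chromene F3.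

3. Step 3 (asymmetric conjugate reduction). The peri benzyloxy group may slow hydride delivery to C4 or erode the facial selectivity, and the lactone may be reduced further or opened. Fallback, setting out from 1 and returning at 5: phloroglucinol 1 would be benzylated twice (BnBr, K2CO3, DMF) to 3,5-bis(benzyloxy)phenol F4. An iminium-catalysed Friedel–Crafts alkylation and hemiacetalisation of F4 with (E)-5-methylhex-2-enal (diphenylprolinol trimethylsilyl ether of the antipode that gives the 4S centre, benzoic acid, toluene) would give (4S)-5,7-bis(benzyloxy)-4-(2-methylpropyl)-3,4-dihydro-2H-chromen-2-ol F5. Oxidation of this lactol (PhI(OAc)2, TEMPO cat., CH2Cl2) would return the route to lactone 5.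

**Further compounds**

F1 | step 6 | cyclopent-3-en-1-ylmagnesium iodide | I[Mg]C1CC=CC1
F2 | step 6 | (5S)-5-[2,4-bis(benzyloxy)-6-hydroxyphenyl]-3-(cyclopent-3-en-1-yl)-2,7-dimethyloct-1-en-3-ol (both C3 epimers) | CC(C)C[C@@H](CC(O)(C(C)=C)C1CC=CC1)c1c(O)cc(OCc2ccccc2)cc1OCc1ccccc1
F3 | step 6 | (2S,4S)-5,7-bis(benzyloxy)-2-(cyclopent-3-en-1-yl)-4-(2-methylpropyl)-2-(prop-1-en-2-yl)-3,4-dihydro-2H-chromene | CC(C)C[C@H]1C[C@](C(C)=C)(Oc3cc(OCc4ccccc4)cc(OCc4ccccc4)c31)C1CC=CC1
F4 | step 3 | 3,5-bis(benzyloxy)phenol | Oc1cc(OCc2ccccc2)cc(OCc2ccccc2)c1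
F5 | step 3 | (4S)-5,7-bis(benzyloxy)-4-(2-methylpropyl)-3,4-dihydro-2H-chromen-2-ol (both C2 anomers) | CC(C)C[C@H]1CC(O)Oc2cc(OCc3ccccc3)cc(OCc3ccccc3)c21
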